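The runs come from a simulation from invented constants.

Into a closed, stirred vessel at constant temperature goes X; D appears, peaks and sags, and you have two earlier runs to go on before the new flask.

| flask | X | remark | time |
|---|---|---|---|
| summer | 0.025 M | run made earlier |  |
| autumn | 0.10 M | run made earlier |  |
| flask | 0.050 M |  | 8.0 h |

| run | time / h | D / % |
|---|---|---|
| summer | 0.0500 | 11.0 |
| summer | 0.200 | 17.9 |
| summer | 1.00 | 16.7 |
| summer | 5.00 | 15.0 |
| autumn | 0.0500 | 26.7 |
| autumn | 0.200 | 19.7 |
| autumn | 1.00 | 14.2 |
| autumn | 5.00 | 11.4 |

(each reading ± 0.5 percentage points)

- percentages count the X that a species holds: one D counts as two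
- the numbers in the tables scatter with a standard deviation of 0.5 percentage points

- the best time, 8.0 h at the latest, for D
- the amount of D, in percent of the X charged, at that time
- the first time at which D reaches 6.7%, in the same percent, in min

Read the two tables against each other. The summer reading at 0.200 h has a charge-time of 18.0 M·s, charge multiplied by time run (the reduced time of second-order kinetics). If every step took two partners, equal charge-time would give equal percentages: that is your zero.

The autumn reading at 0.0500 h has the same charge-time, yet reads 26.7% against 17.9%, with a scatter of 0.5 points. The summer run took longer to get there, so I suspect a one-partner step running by the clock.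

These are also the highest readings of their runs, so I take that charge-time as the peak, a rough reading from points that lie far apart. Your flask has twice the summer charge and half the autumn one, which puts its peak near 0.100 h. Summer to autumn is two doublings, so I let each gain 4.4 points and expect the flask to reach 22.3%. A straight line in charge-time, from zero through the first summer reading, brings the flask to 6.7% at 0.914 min.

The forecast, holding that “the higher the charge, the higher and earlier its peak”, gave 22% at 0.15 h, a later peak than mine, and 0.75 min for the level.

The flask gives 22.4% at 0.119 h, and 6.7% at 0.713 min.

    2 X → D (k = 0.0182 M⁻¹ s⁻¹)
    D ⇌ Q (K = 2.40, k = 0.00211 s⁻¹)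
    X + D → L (k = 0.0285 M⁻¹ s⁻¹)

The flask's best time has a charge-time of 21.4 M·s, against 18.0 M·s read from the runs, and its peak stands at 22.4% against my 22.3%. The one-partner step is D ⇌ Q, whose relaxation half-life by this step alone, both ways together, is 0.0644 h, shorter than that best time. The neighbour flask at 0.20 M lies one doubling above autumn, so the same reckoning gives it a peak of 31.1%, at the peak charge-time read from the runs, reached there after 0.0250 h. That neighbour flask peaks at 30.9%, and at its end it holds 10.7% as D.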